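(The data come from a simulation from invented constants; scatter was added.)

**Sunday's puzzle.** Sunday's run charged more Q than G, 0.14 M against 0.090 M, yet its highest reading of D is 70.9% at 0.208 d, with 28.0% of G still free. By 2.50 d, D reads 37.9%.

| setting | Saturday's | Sunday's | flask |
|---|---|---|---|
| G | 0.090 M | 0.090 M | 0.090 M |
| Q | 0.088 M | 0.14 M | 0.0630 M |
| remark | run made earlier | run made earlier |  |
| time |  |  | 4.0 d |

| run | time / d | D / % | G / % |
|---|---|---|---|
| Saturday's | 0.0556 | 42.1 | 57.4 |
| Saturday's | 0.104 | 48.8 | 49.5 |
| Saturday's | 0.208 | 51.5 | 47.3 |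
| Saturday's | 0.333 | 51.6 | 49.2 |
| Saturday's | 0.625 | 48.2 | 50.8 |
| Saturday's | 1.25 | 41.3 | 57.3 |
| Saturday's | 2.50 | 29.1 | 69.4 |
| Sunday's | 0.0556 | 58.6 | 40.7 |
| Sunday's | 0.104 | 67.6 | 30.8 |
| Sunday's | 0.208 | 70.9 | 28.0 |
| Sunday's | 0.333 | 69.4 | 29.0 |
| Sunday's | 0.625 | 64.4 | 33.7 |
| Sunday's | 1.25 | 52.8 | 44.4 |
| Sunday's | 2.50 | 37.9 | 60.4 |

(scatter of a reading: 0.5 percentage points)

- time, not beyond 4.0 d, at which the flask holds most D
- the amount of D, in percent of the G charged, at that time

**Balance of Q.** Charged Q equals c(Q) + c(D) + c(E) + c(X) + c(Z), so D holds a share of the charge and the other terms hold the rest. Call the **capture share** the peak c(D) per charged Q. The highest readings give 52.8% on Saturday and 45.6% on Sunday, which clears the puzzle: at that reading Sunday's D held under half of the Q charged, and the balance puts the rest in the other terms.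

**My reckoning.** The flask charges Q as the limiting reagent. A straight line through the two shares, taken against charged Q, falls by 1.38 /M and gives as an estimate for this flask a capture share of 56.2%, hence D at 39.4% of the G charged. Saturday's top two readings lie within the scatter of each other, so this reckoning takes the time of Sunday's highest reading for the flask, near 0.208 d.

**The forecast.** It gives 38% at 0.3 d, later than the time reckoned above, holding that “With less Q, the approach is slower”.

**The result.** The flask peaks at 0.218 d with D at 39.5% of the G charged, earlier than forecast.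

    G + Q ⇌ D (K = 220 /M, k = 9.00 /M/h)
    G + Q ⇌ E (K = 79.0 /M, k = 0.140 /M/h)
    Q ⇌ X (K = 1.40, k = 0.170 /h)
    Q → Z (k = 0.240 /h)

At that moment the flask's Z stands at 0.0165 M and its X at 0.00734 M. The flask's capture share comes to 56.4%, against 56.2% reckoned. For the neighbour charged with 0.016 M of Q, the same line gives D at 11.2% of G, and that flask peaks at 11.0%.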